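# Ombuin 3-O-sulfate by pinacol closure of ring C at C3–C4

## Analysis of the target

Ombuin 3-O-sulfate is a flavonol in which ring A (benzene) is fused to ring C (a 4-pyranone) and ring B (an aryl group) sits on C2. It has no stereocenter and no stereogenic double bond, so the whole problem is one of oxygen pattern: O7 and O4' are methyl ethers, O5 and O3' are free hydroxyls, and the enolic O3 carries a hydrogen sulfate. The enol sulfate monoester is the fragile group, since acid cleaves it (its own acidity included) and it would not pass a Lewis acid, a hydride or a one-electron reductant, so it has to go on last. The 5-OH is hydrogen-bonded to the C4 carbonyl, which lowers its reactivity and, in the methyl ether, makes O5–CH3 the one ether a chelating Lewis acid will cut. The synthesis is hard for two reasons: the 3-oxygenated pyranone has to be built on a phloroglucinol-type ring A without losing the difference between O5 and O7, and one sulfate has to be placed on O3 beside two other hydroxyls. The strategy rests on C3 and C4 of ring C, which are neighbours that both carry oxygen; C4 is bonded to ring A at C4a, and C3 is bonded to C2, which hangs from ring A through O1. The C3–C4 bond can therefore be made by reductive coupling of two aldehyde carbons.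

## Retrosynthetic reasoning

**O3–S bond.** The sulfate ester is cut first, so it is made last, because no other operation of the route tolerates it. Target 16 comes from its tetrabutylammonium salt 15, and 15 from ombuin 14. The forward step has to sulfate O3 only. The 5-OH is tied up in its hydrogen bond, the 3'-OH is an unconjugated and weakly acidic phenol, and the 3-OH is enolic, which is the basis for selectivity.

**O5–CH3 and O3'–benzyl bonds.** Ombuin 14 is traced to its 5-methyl ether 13, and 13 to the 3'-benzyl ether 12. Methyl is kept on O5 because ring A can then be bought with both methyl ethers in place (6), and only the one peri to the C4 carbonyl is removable by chelation. Benzyl on O3' survives hydride, one-electron reduction and oxidation. It is removed by hydrogenolysis before the Lewis acid step, so that no benzyl cation is released next to the nucleophilic ring A.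

**Oxidation level of ring C.** No bond is cut here. Flavonol 12 is the enol tautomer of the 3,4-dione 11, and 11 is the twofold oxidation product of the 3,4-diol 10. This means the three stereocenters of 10 need no control, because C2, C3 and C4 all end up sp2.

**C3–C4 bond (key disconnection).** Diol 10 is cut between its two carbinol carbons to give dialdehyde 9. Both carbons bear oxygen, so each can come from a carbonyl group. The two carbonyls of 9 are four atoms apart (C4a, C8a, O1, C2), which is the spacing for a six-membered ring. A cut at O1–C2 or C2–C3 would not use the two oxygens in this way. The gain is that ring C arises with O3 and O4 already in place, from a precursor whose two halves are held together by one ether bond. The forward reaction needs a one-electron reductant (divalent samarium) to reduce the ring A aldehyde first, and the C–C bond must form before the α-aryloxy aldehyde can lose its aryloxide.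

**Oxidation level of the precursor.** Dialdehyde 9 is traced to diol 8, and 8 to aldehyde ester 7. The aliphatic aldehyde cannot be carried through the ether-forming step, so it travels as an ester. An ester cannot be reduced to the aldehyde selectively beside an aryl aldehyde, so both carbonyls are taken down to alcohols in 8 and brought back up together.

**O1–C2 bond.** Aldehyde ester 7 is cut at the ether bond into bromide 5 and phenol 6. C2 is benzylic and α to a carbonyl, which makes it a very good SN2 carbon, and O1 is the phenol oxygen of 6. This is the convergent step that joins rings A and B. The forward reaction must alkylate on oxygen without letting the ester enolate add to the neighbouring aldehyde.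

**C2–Br bond and benzyl groups.** Bromide 5 comes from ester 3 through silyl ketene acetal 4. An ionic bromination is chosen because a radical one would also attack the OCH2Ph position. Ester 3 comes from acid 1 and two equivalents of bromide 2 in one operation. The benzyl ester is a throw-away group that the hydride step removes.

## Alternatives that were turned down

Alternative 1: ring A by polyketide-type Claisen closure. The cut is made in ring A, between the carbons that become C4a and C5. The forward key step treats the linear cinnamoyl triketo ester A2 with Mg(OMe)2 in methanol. The enolate carbon next to the cinnamoyl ketone attacks the ester carbon, and the ring aromatizes to the 2,4,6-trihydroxyphenyl chalcone A1.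
- For: it builds the aromatic ring and its 1,3,5-oxygen pattern from an acyclic chain in one step. O5 would be free from the start, so no Lewis-acid demethylation would be needed. On that point it is stronger than the chosen route.
- Against: A2 is a poly-β-carbonyl compound that must be assembled by repeated enolate acylations and handled as an enol mixture. Aldol closure in the other direction and lactonization to a pyranone compete with the Claisen mode. A1 then needs a selective mono-methylation, and ring C and the C3 oxygen are still entirely unmade.
- Comparison: the key step is spent on a ring that is commercially available with O7 already methylated (6). The chosen strategy buys ring A and puts its effort into ring C, which is where the functional difficulty of the target lies.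

Alternative 2: ring C closed at O1–C8a by intramolecular SNAr. The cut is the aryl–oxygen bond of the pyranone. In the forward key step the enolate of the 2-benzyloxy-1,3-diketone A4, formed with K2CO3 in hot DMF, displaces the ortho fluoride through its ring B side oxygen. The product is the protected flavonol A3.
- For: the ring closes at the flavonol oxidation level with O3 already installed, there are no redox adjustments and no diastereomer mixtures, and one hydrogenolysis would free both O3 and O3'. The closure is ionic and is probably more dependable than a one-electron coupling. On that point it is stronger.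
- Against: the fluoroarene is activated only by its ortho carbonyl. That carbonyl is part of the delocalized enolate and is further damped by two methoxy donors ortho and para to it, so the displacement needs heat. The fluorinated aroyl half is not a stock compound and its preparation by acylation of the corresponding fluoroarene is regiochemically ambiguous. The central benzyloxy diketone needs several steps of its own.
- Comparison: the overall length would be similar. The chosen strategy offers two commercial halves with all oxygens correctly placed, no aryl C–O bond to make on a deactivated ring, and a key step at −78 °C.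

Alternative 3: ring C closed at C4–C4a by Friedel–Crafts acylation. The cut is the acyl–aryl bond. In the forward key step trifluoroacetic anhydride converts the (Z)-aryloxyacrylic acid A6 into a mixed anhydride. Its acyl carbon attacks an ortho carbon of the dimethoxyphenoxy ring to give flavone A5.
- For: the phloroglucinol-type ring is an ideal nucleophile, and its symmetry makes both ortho carbons equivalent. A6 would be reached in two operations from a symmetric phenol and a propiolate. It is the shortest way to the bicyclic core, and stronger than the chosen route on step count up to ring closure.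
- Against: A5 is a flavone with hydrogen on C3. The oxygen that must carry the sulfate would have to be introduced afterwards by oxidation of the C2=C3 bond or of a C3 anion on an electron-rich substrate. That adds steps and moves the main risk to a late C–H oxidation.
- Comparison: in the chosen strategy both C3 and C4 carry their oxygens from the aldehyde stage. The flavonol then arises by changing the oxidation state of existing C–O bonds, not by making a new one.

Key step: step 6

Assumption: the target is taken as the free hydrogen sulfate as drawn; because such an acid slowly hydrolyses itself, it would be released cold from its tetrabutylammonium salt at the very end and kept as a cold solution or stored as a salt.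

## Route

Step 1
Reactants: 1 3-hydroxy-4-methoxyphenylacetic acid; 2 benzyl bromide
Product: 3 benzyl 2-(3-benzyloxy-4-methoxyphenyl)acetate
Conditions: BnBr (2.3 equiv), K2CO3, DMF, 60 °C
Reagents that add atoms: benzyl bromide (second equivalent of 2), BrCc1ccccc1
Why: Williamson ether synthesis and carboxylate O-alkylation in one pot: K2CO3 deprotonates the acid and the phenol, and each anion displaces bromide from one equivalent of 2 by SN2, so two benzyl groups are taken up. The benzyl ester is lost again in step 4, so no separate esterification is needed.

Step 2
Reactants: 3 benzyl 2-(3-benzyloxy-4-methoxyphenyl)acetate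
Product: 5 benzyl 2-bromo-2-(3-benzyloxy-4-methoxyphenyl)acetate (racemic), via silyl ketene acetal 4 (not isolated)
Conditions: LiN(SiMe3)2, THF, −78 °C; Me3SiCl; NBS, −78 → 0 °C
Reagents that add atoms: N-bromosuccinimide, O=C1CCC(=O)N1Br
Why: Deprotonation α to the ester and silylation give ketene acetal 4, whose electrophilic bromination by NBS at −78 °C should be far faster than attack on the arene; this ionic path avoids radical conditions that would also brominate the OCH2Ph position. The new stereocenter forms racemic, which does not matter because it becomes sp2 C2 of the flavonol.

Step 3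
Reactants: 5 benzyl 2-bromo-2-(3-benzyloxy-4-methoxyphenyl)acetate; 6 2-hydroxy-4,6-dimethoxybenzaldehyde
Product: 7 benzyl 2-(3-benzyloxy-4-methoxyphenyl)-2-(2-formyl-3,5-dimethoxyphenoxy)acetate (racemic)
Conditions: K2CO3, DMF, 0 °C → rt
Reagents that add atoms: none
Why: Williamson ether synthesis: the phenoxide of 6 displaces bromide by SN2 at a carbon that is both benzylic and α to the ester, forming the O1–C2 bond. The mild carbonate base, room temperature and the low electrophilicity of the 2,4,6-trioxygenated aldehyde should hold back intramolecular aldol addition of the ester enolate.

Step 4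
Reactants: 7 benzyl 2-(3-benzyloxy-4-methoxyphenyl)-2-(2-formyl-3,5-dimethoxyphenoxy)acetate
Product: 8 2-(3-benzyloxy-4-methoxyphenyl)-2-[2-(hydroxymethyl)-3,5-dimethoxyphenoxy]ethan-1-ol (racemic)
Conditions: LiAlH4, THF, 0 °C → rt; H2O, aq NaOH work-up
Reagents that add atoms: none
Why: LiAlH4 reduction takes the benzyl ester to the primary alcohol (releasing benzyl alcohol) and the aldehyde to the benzylic alcohol in one operation; aryl ethers are inert. The work-up is kept basic because the 2,4,6-trioxygenated benzylic alcohol ionizes easily in acid.

Step 5
Reactants: 8 2-(3-benzyloxy-4-methoxyphenyl)-2-[2-(hydroxymethyl)-3,5-dimethoxyphenoxy]ethan-1-ol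
Product: 9 2-[1-(3-benzyloxy-4-methoxyphenyl)-2-oxoethoxy]-4,6-dimethoxybenzaldehyde (racemic)
Conditions: Dess–Martin periodinane (2.5 equiv), NaHCO3, CH2Cl2, 0 °C → rt
Reagents that add atoms: none
Why: Dess–Martin oxidation of both primary alcohols under buffered conditions; it is preferred to an oxalyl chloride/DMSO protocol because HCl released before the amine is added could ionize the electron-rich benzylic alcohol, and because no amine is present to enolize the α-aryloxy aldehyde. The two hydroxyls are too far apart for a five- or six-membered lactol, so over-oxidation to a lactone is not expected; 9 would be used at once without chromatography.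

Step 6
Reactants: 9 2-[1-(3-benzyloxy-4-methoxyphenyl)-2-oxoethoxy]-4,6-dimethoxybenzaldehyde
Product: 10 2-(3-benzyloxy-4-methoxyphenyl)-5,7-dimethoxychromane-3,4-diol (racemic, mixture of diastereomers)
Conditions: SmI2 (2.5 equiv, 0.1 M), THF, −78 → −20 °C, slow addition of 9; aq NH4Cl
Reagents that add atoms: none
Why: Single-electron transfer from divalent samarium to the conjugated ring A aldehyde gives a samarium-bound ketyl at C4, which adds to the C3 aldehyde held four atoms away; a second electron reduces the resulting alkoxy radical and the product leaves as a samarium diolate that is protonated on work-up. The closest known reaction type is the SmI2-mediated intramolecular pinacol coupling of 1,6-dialdehydes, α-alkoxy dialdehydes included, to cyclic 1,2-diols. Ring C closes in a 6-exo-trig mode, the C4 radical attacking carbonyl carbon C3 with the C=O bond outside the new ring. C3 and C4 are the new stereocenters: trivalent samarium bridging both oxygens in the bond-forming transition state should favour the 3,4-cis diol, and the pseudo-equatorial C2 aryl group should place the C3 oxygen trans to itself, but neither relation needs control because C2, C3 and C4 all become sp2 in step 7. The selectivity needed is in the first electron transfer, since a ketyl at the α-aryloxy aldehyde could expel the ring A phenoxide. Conjugation with ring A and the two ortho oxygens that can chelate samarium favour the aryl aldehyde, but its three alkoxy donors raise its reduction potential and narrow the usual aryl-over-alkyl margin. The reaction is therefore run at −78 °C without HMPA or methanol, both of which speed up α-heteroatom cleavage, and 9 is added slowly to excess reductant under dilution so that ring closure stays ahead of fragmentation and of intermolecular coupling.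

Step 7
Reactants: 10 2-(3-benzyloxy-4-methoxyphenyl)-5,7-dimethoxychromane-3,4-diol
Product: 12 2-(3-benzyloxy-4-methoxyphenyl)-3-hydroxy-5,7-dimethoxy-4H-chromen-4-one, via chromane-3,4-dione 11 (not isolated)
Conditions: IBX (3 equiv), DMSO, rt; aq NaHCO3 work-up
Reagents that add atoms: none
Why: IBX oxidizes 1,2-diols to 1,2-diketones without glycol cleavage and without strong acid, so both carbinols of 10 should be taken to dione 11. The C2–H of 11 is benzylic, α to the C3 ketone and α to O1, and its enolization creates the aromatic 4-pyranone, so 11 should tautomerize to the diosphenol (flavonol) 12 in the flask or on work-up; all three stereocenters disappear.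

Step 8
Reactants: 12 2-(3-benzyloxy-4-methoxyphenyl)-3-hydroxy-5,7-dimethoxy-4H-chromen-4-one
Product: 13 3-hydroxy-2-(3-hydroxy-4-methoxyphenyl)-5,7-dimethoxy-4H-chromen-4-one
Conditions: H2 (1 atm), 10% Pd/C, EtOAc–MeOH, rt
Reagents that add atoms: none
Why: Hydrogenolysis of the aryl benzyl ether over palladium on carbon; the tetrasubstituted C2=C3 bond of the pyranone and the methyl ethers should not be reduced. The benzyl group goes before the Lewis acid step so that no benzyl cation is formed next to ring A.

Step 9
Reactants: 13 3-hydroxy-2-(3-hydroxy-4-methoxyphenyl)-5,7-dimethoxy-4H-chromen-4-one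
Product: 14 ombuin, 3,5-dihydroxy-2-(3-hydroxy-4-methoxyphenyl)-7-methoxy-4H-chromen-4-one
Conditions: BCl3 (4 equiv), CH2Cl2, −78 → 0 °C; H2O
Reagents that add atoms: none
Why: Chelation-controlled ether cleavage: boron held between the C4 carbonyl oxygen and the peri O5 activates that O–CH3 bond for attack by chloride, whereas the methyl ethers on O7 and O4' have no such chelate and should survive at 0 °C. The free 3-OH and 3'-OH only form borates, which are hydrolysed on work-up.

Step 10
Reactants: 14 ombuin
Product: 16 Ombuin 3-O-sulfate, via tetrabutylammonium ombuin 3-sulfate 15 (not isolated)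
Conditions: Bu4NHSO4 (1.2 equiv), DCC, pyridine, 4 °C → rt; cold 0.1 M HCl, C18 reversed phase
Reagents that add atoms: tetrabutylammonium hydrogen sulfate, CCCC[N+](CCCC)(CCCC)CCCC.OS(=O)(=O)[O-]
Why: Carbodiimide-mediated O-sulfation: DCC activates hydrogen sulfate as an O-sulfoisourea that transfers SO3 to a hydroxyl, giving the monoester as salt 15 under non-acidic conditions. This reagent is known to sulfate flavonoid hydroxyls in order of acidity and to leave a chelated 5-OH and a 3'-OH alone, so with O7 and O4' methylated the enolic 3-OH of 14 should react first. Brief cold acidification and reversed-phase separation exchange the cation for a proton to give 16.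

## Compound list

1 | 3-hydroxy-4-methoxyphenylacetic acid | COc1ccc(CC(=O)O)cc1O | starting material
2 | benzyl bromide | BrCc1ccccc1 | starting material
3 | benzyl 2-(3-benzyloxy-4-methoxyphenyl)acetate | COc1ccc(CC(=O)OCc2ccccc2)cc1OCc1ccccc1 | intermediate
4 | {[1-(benzyloxy)-2-(3-benzyloxy-4-methoxyphenyl)ethenyl]oxy}trimethylsilane, silyl ketene acetal of 3 (E/Z mixture) | COc1ccc(C=C(OCc2ccccc2)O[Si](C)(C)C)cc1OCc1ccccc1 | intermediate (not isolated)
5 | benzyl 2-bromo-2-(3-benzyloxy-4-methoxyphenyl)acetate (racemic) | COc1ccc(C(Br)C(=O)OCc2ccccc2)cc1OCc1ccccc1 | intermediate
6 | 2-hydroxy-4,6-dimethoxybenzaldehyde | COc1cc(O)c(C=O)c(OC)c1 | starting material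
7 | benzyl 2-(3-benzyloxy-4-methoxyphenyl)-2-(2-formyl-3,5-dimethoxyphenoxy)acetate (racemic) | COc1cc(OC)c(C=O)c(OC(C(=O)OCc2ccccc2)c2ccc(OC)c(OCc3ccccc3)c2)c1 | intermediate
8 | 2-(3-benzyloxy-4-methoxyphenyl)-2-[2-(hydroxymethyl)-3,5-dimethoxyphenoxy]ethan-1-ol (racemic) | COc1cc(OC)c(CO)c(OC(CO)c2ccc(OC)c(OCc3ccccc3)c2)c1 | intermediate
9 | 2-[1-(3-benzyloxy-4-methoxyphenyl)-2-oxoethoxy]-4,6-dimethoxybenzaldehyde (racemic) | COc1cc(OC)c(C=O)c(OC(C=O)c2ccc(OC)c(OCc3ccccc3)c2)c1 | intermediate
10 | 2-(3-benzyloxy-4-methoxyphenyl)-5,7-dimethoxychromane-3,4-diol (racemic, mixture of diastereomers) | COc1cc(OC)c2c(c1)OC(c1ccc(OC)c(OCc3ccccc3)c1)C(O)C2O | intermediate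
11 | 2-(3-benzyloxy-4-methoxyphenyl)-5,7-dimethoxychromane-3,4-dione (racemic) | COc1cc(OC)c2c(c1)OC(c1ccc(OC)c(OCc3ccccc3)c1)C(=O)C2=O | intermediate (not isolated)
12 | 2-(3-benzyloxy-4-methoxyphenyl)-3-hydroxy-5,7-dimethoxy-4H-chromen-4-one | COc1cc(OC)c2c(=O)c(O)c(-c3ccc(OC)c(OCc4ccccc4)c3)oc2c1 | intermediate
13 | 3-hydroxy-2-(3-hydroxy-4-methoxyphenyl)-5,7-dimethoxy-4H-chromen-4-one | COc1cc(OC)c2c(=O)c(O)c(-c3ccc(OC)c(O)c3)oc2c1 | intermediate
14 | ombuin, 3,5-dihydroxy-2-(3-hydroxy-4-methoxyphenyl)-7-methoxy-4H-chromen-4-one | COc1cc(O)c2c(=O)c(O)c(-c3ccc(OC)c(O)c3)oc2c1 | intermediate
15 | tetrabutylammonium ombuin 3-sulfate | COc1cc(O)c2c(=O)c(OS(=O)(=O)[O-])c(-c3ccc(OC)c(O)c3)oc2c1.CCCC[N+](CCCC)(CCCC)CCCC | intermediate (not isolated)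
16 | Ombuin 3-O-sulfate | COc1cc(O)c2c(=O)c(OS(=O)(=O)O)c(-c3ccc(OC)c(O)c3)oc2c1 | target

## Step count and risk

Total step count: 10. Longest linear sequence: 10 steps (1 → 16); phenol 6 enters at step 3.

**Step 6 (key step).** What may go wrong is electron transfer to the α-aryloxy aldehyde followed by loss of the ring A phenoxide. Plain reduction of the aldehydes to alcohols and intermolecular coupling are further risks. The cause is that the ring A carbonyl is deactivated by three donor oxygens, so its advantage over the aliphatic aldehyde is small. The fallback sets out from 9 and returns at 10, and it makes C3–C4 as an alkene without any reduction. Double Wittig methylenation of 9 (Ph3P=CH2, THF, −78 °C → rt) should give the diene 1-{[1-(3-benzyloxy-4-methoxyphenyl)prop-2-en-1-yl]oxy}-2-ethenyl-3,5-dimethoxybenzene F1. Ring-closing metathesis with second-generation Grubbs catalyst (CH2Cl2, 40 °C) should then give 2-(3-benzyloxy-4-methoxyphenyl)-5,7-dimethoxy-2H-chromene F2. Dihydroxylation with catalytic OsO4 and N-methylmorpholine N-oxide, expected anti to the C2 aryl group, gives 10 as its 2,3-trans-3,4-cis diastereomer, which goes into step 7 unchanged.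

**Step 3.** What may go wrong is aldol ring closure of the ester enolate onto the ortho aldehyde under the carbonate base, which would form a dihydrobenzofuran. Solvolysis of the labile benzylic bromide before the hydrogen-bonded, weakly nucleophilic phenoxide reacts is the other risk. The fallback sets out from 3 (with 6) and returns at 7, and it also bypasses step 2. Diazo transfer to 3 with p-acetamidobenzenesulfonyl azide and DBU in MeCN gives benzyl 2-(3-benzyloxy-4-methoxyphenyl)-2-diazoacetate F3. Slow addition of F3 to phenol 6 and catalytic Rh2(OAc)4 in CH2Cl2 forms the O1–C2 bond by carbene O–H insertion without any base.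

**Step 7.** What may go wrong is further oxidation of the electron-rich enol of 12 by excess pentavalent iodine, or stalling at the α-ketol stage. The fallback sets out from 10 and returns at 12, and it splits the oxidation into two single-purpose steps. DDQ in CH2Cl2 should oxidize only the very electron-rich benzylic C4 carbinol to give 2-(3-benzyloxy-4-methoxyphenyl)-3-hydroxy-5,7-dimethoxychroman-4-one F4. Heating F4 with I2 and KOAc in AcOH, the classical dehydrogenation of dihydroflavonols through the enediol, should give 12.

**Step 10.** What may go wrong is competing sulfation at the 3'-OH or double sulfation, and hydrolysis of the enol sulfate during acidification. The fallback sets out from 14 and returns at 16, and it replaces chemical selectivity by enzymatic selectivity. Exhaustive sulfation with SO3·NMe3 and K2CO3 in DMF should give dipotassium ombuin 3,3'-disulfate F5, with the chelated 5-OH left free. Arylsulfatase in buffer hydrolyses phenolic sulfates but not the enolic 3-sulfate of a flavonol, so it should remove the 3'-sulfate and leave potassium ombuin 3-sulfate F6. Cold acidification and reversed-phase separation as in step 10 give 16.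

## Further compounds

F1 | step 6 | 1-{[1-(3-benzyloxy-4-methoxyphenyl)prop-2-en-1-yl]oxy}-2-ethenyl-3,5-dimethoxybenzene (racemic) | COc1cc(OC)c(C=C)c(OC(C=C)c2ccc(OC)c(OCc3ccccc3)c2)c1
F2 | step 6 | 2-(3-benzyloxy-4-methoxyphenyl)-5,7-dimethoxy-2H-chromene (racemic) | COc1cc(OC)c2c(c1)OC(c1ccc(OC)c(OCc3ccccc3)c1)C=C2
F3 | step 3 | benzyl 2-(3-benzyloxy-4-methoxyphenyl)-2-diazoacetate | COc1ccc(C(=[N+]=[N-])C(=O)OCc2ccccc2)cc1OCc1ccccc1
F4 | step 7 | 2-(3-benzyloxy-4-methoxyphenyl)-3-hydroxy-5,7-dimethoxychroman-4-one (racemic, mixture of diastereomers) | COc1cc(OC)c2c(c1)OC(c1ccc(OC)c(OCc3ccccc3)c1)C(O)C2=O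
F5 | step 10 | dipotassium ombuin 3,3'-disulfate | COc1cc(O)c2c(=O)c(OS(=O)(=O)[O-])c(-c3ccc(OC)c(OS(=O)(=O)[O-])c3)oc2c1.[K+].[K+]
F6 | step 10 | potassium ombuin 3-sulfate | COc1cc(O)c2c(=O)c(OS(=O)(=O)[O-])c(-c3ccc(OC)c(O)c3)oc2c1.[K+]
A1 | alternative 1 | (E)-3-(3-benzyloxy-4-methoxyphenyl)-1-(2,4,6-trihydroxyphenyl)prop-2-en-1-one | O=C(/C=C/c1ccc(OC)c(OCc2ccccc2)c1)c1c(O)cc(O)cc1O
A2 | alternative 1 | methyl (E)-9-(3-benzyloxy-4-methoxyphenyl)-3,5,7-trioxonon-8-enoate | COC(=O)CC(=O)CC(=O)CC(=O)/C=C/c1ccc(OC)c(OCc2ccccc2)c1
A3 | alternative 2 | 3-(benzyloxy)-2-(3-benzyloxy-4-methoxyphenyl)-5,7-dimethoxychromen-4-one | COc1cc(OC)c2c(=O)c(OCc3ccccc3)c(-c3ccc(OC)c(OCc4ccccc4)c3)oc2c1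
A4 | alternative 2 | 2-(benzyloxy)-1-(3-benzyloxy-4-methoxyphenyl)-3-(2-fluoro-4,6-dimethoxyphenyl)propane-1,3-dione | COc1cc(F)c(C(=O)C(OCc2ccccc2)C(=O)c2ccc(OC)c(OCc3ccccc3)c2)c(OC)c1
A5 | alternative 3 | 2-(3-benzyloxy-4-methoxyphenyl)-5,7-dimethoxychromen-4-one | COc1cc(OC)c2c(=O)cc(-c3ccc(OC)c(OCc4ccccc4)c3)oc2c1
A6 | alternative 3 | (Z)-3-(3-benzyloxy-4-methoxyphenyl)-3-(3,5-dimethoxyphenoxy)acrylic acid | OC(=O)/C=C(\Oc1cc(OC)cc(OC)c1)c1ccc(OC)c(OCc2ccccc2)c1
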